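**Retrosynthetic overview**

- Feature: the five-membered ring C1–C2–C3–C4–C5 is a masked 3-methylcyclopent-2-enone. C4 (isopropyl carbinol) is its carbonyl, C1 (quaternary, methyl-bearing) its β-carbon, and C5 its α-carbon, which carries the oxygenated C6.
- Last disconnection: the C6–O aroyl ester. Before it, the C8=C9–C10=O enone of the seven-membered ring (C1, C5, C6, C7, C8, C9, C10) is opened at C8–C9 to a C10 enol silane and a C8 ketal (directed aldol, then loss of the C8 alkoxy group).
- The C4 carbinol comes from isopropyl addition to the cyclopentanone. The C9=C10 enol silane comes from the 1-silylvinyl group, without acid, so the C8 ketal is kept.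
- Key disconnection: C1–C10 and C5–C6, made in one flask by catalytic enantioselective conjugate addition of a 1-silylvinyl aluminium reagent to 3-methylcyclopentenone and aldol capture of the enolate by the ketal aldehyde.
- Ring order: the cyclopentane is bought; the cycloheptenone is formed in step 8.

Key step: step 3

Numbering: daucane numbering is used throughout. C1 is the quaternary ring-fusion carbon (methyl), C2 and C3 are CH2, C4 carries isopropyl and OH, C5 is the ring-fusion CH, C6 carries the ester oxygen, C7 is CH2, C8 carries methyl, C9 is the alkene CH, C10 is the ketone. The target is 1S,4R,5S,6S.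

Assumption: the sense of induction at C1 is fixed by the antipode of the chiral carbene ligand L; the antipode that gives 1S is used. L = trans-1-(2,6-diethylphenyl)-4,5-diphenyl-3-(2-sulfonatophenyl)imidazolin-2-ylidene, used as its disilver complex Ag2L2.

Remark: ethyl (2-methyl-1,3-dioxolan-2-yl)acetate, the ethylene ketal of ethyl acetoacetate, is a commercial fragrance chemical and is taken as bought.

**Step 1**
Reactants: 1 ethynyltrimethylsilane
Product: 2 diisobutyl[1-(trimethylsilyl)ethenyl]aluminium (used as a solution)
Conditions: DIBAL-H (1.0 equiv), hexanes/THF 5:1, 55 °C, 2 h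
Reagents that add atoms: diisobutylaluminium hydride, CC(C)C[AlH]CC(C)C
Why: Hydroalumination of a silylacetylene places aluminium on the silicon-bearing carbon, so the 1-silylvinylalane forms regioselectively and no stereocentre is involved.

**Step 2**
Reactants: 3 ethyl (2-methyl-1,3-dioxolan-2-yl)acetate
Product: 4 (2-methyl-1,3-dioxolan-2-yl)acetaldehyde
Conditions: DIBAL-H (1.05 equiv), CH2Cl2, −78 °C; MeOH, aq. potassium sodium tartrate
Reagents that add atoms: none
Why: Partial ester reduction with DIBAL-H at −78 °C stops at the aluminium hemiacetal, which gives the aldehyde on work-up while the ketal is untouched.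

**Step 3**
Reactants: 5 3-methylcyclopent-2-en-1-one; 2 diisobutyl[1-(trimethylsilyl)ethenyl]aluminium; 4 (2-methyl-1,3-dioxolan-2-yl)acetaldehyde
Product: 7 (2S,3S)-2-[(1S)-1-hydroxy-2-(2-methyl-1,3-dioxolan-2-yl)ethyl]-3-methyl-3-[1-(trimethylsilyl)ethenyl]cyclopentan-1-one, via diisobutylaluminium enolate 6 (not isolated)
Conditions: 2 (2.5 equiv), Cu(OTf)2 (5 mol%), Ag2L2 (2.5 mol%), THF, 22 °C, 15 min; then 4 (3 equiv), −78 → −40 °C; aq. potassium sodium tartrate
Reagents that add atoms: none
Why: The carbene–copper complex formed from Cu(OTf)2 and Ag2L2 takes the 1-silylvinyl group from aluminium and adds it to C1 of the enone (C1–C10), leaving the aluminium enolate 6, whose C5 then adds to the aldehyde carbon (C5–C6) through a six-membered aluminium-bound chair. The closest known chemistry is the carbene–copper-catalysed enantioselective conjugate addition of silyl-substituted vinylaluminium reagents to β-substituted cyclopentenones, joined to the aldol capture of the metal enolate used in three-component couplings. No ring is closed; two bonds are added to the bought five-membered ring. C1 is set by the chiral catalyst; C5 is set because the aldehyde enters on the enolate face opposite the bulky silylvinyl group, so C6 ends cis to the methyl group; C6 is set by the ring-locked E-enolate in the chair with the aldehyde substituent equatorial, which gives the anti aldol. The step needs 1,4- over 1,2-addition and vinyl over isobutyl transfer, secured by the copper catalyst and the higher transfer aptitude of the sp2 group. It also needs trapping at C5 only, secured because the enolate is generated regiospecifically by the conjugate addition and is not equilibrated at low temperature.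

**Step 4**
Reactants: 7 the aldol adduct
Product: 8 (2S,3S)-2-[(1S)-1-(tert-butyldimethylsilyloxy)-2-(2-methyl-1,3-dioxolan-2-yl)ethyl]-3-methyl-3-[1-(trimethylsilyl)ethenyl]cyclopentan-1-one
Conditions: TBSOTf (1.1 equiv), 2,6-lutidine, CH2Cl2, −78 °C
Reagents that add atoms: tert-butyldimethylsilyl trifluoromethanesulfonate, CC(C)(C)[Si](C)(C)OS(=O)(=O)C(F)(F)F
Why: Silyl triflate silylation of the secondary alcohol at −78 °C is faster than enol silylation of the ketone, and the silyl ether blocks retro-aldol cleavage.

**Step 5**
Reactants: 8 the silyl-protected aldol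
Product: 9 (1R,2S,3S)-2-[(1S)-1-(tert-butyldimethylsilyloxy)-2-(2-methyl-1,3-dioxolan-2-yl)ethyl]-3-methyl-1-(propan-2-yl)-3-[1-(trimethylsilyl)ethenyl]cyclopentan-1-ol
Conditions: iPrMgCl (3 equiv), anhydrous CeCl3 (3 equiv), THF, −78 → 0 °C; aq. NH4Cl
Reagents that add atoms: isopropylmagnesium chloride, CC(C)[Mg]Cl
Why: Organocerium 1,2-addition suppresses enolisation and β-hydride reduction, and in the envelope that keeps the C5 side chain and the C1 silylvinyl group pseudo-equatorial the C1 methyl is pseudo-axial on the side-chain face, so isopropyl should enter from the opposite face and leave the new hydroxyl cis to the methyl and to the C6 chain (4R).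

**Step 6**
Reactants: 9 the tertiary alcohol
Product: 10 α,β-dihydroxysilane: 9 with the CH2=C(SiMe3) group changed to HOCH2–C(OH)(SiMe3) (either configuration at the new carbinol carbon)
Conditions: OsO4 (5 mol%), N-methylmorpholine N-oxide (2 equiv), acetone/H2O 5:1, rt
Reagents that add atoms: osmium tetroxide (catalytic oxygen carrier), O=[Os](=O)(=O)=O; N-methylmorpholine N-oxide, C[N+]1([O-])CCOCC1; water, O
Why: Catalytic OsO4 dihydroxylation attacks the only C=C bond, and the configuration of the new carbinol carbon does not matter because step 7 destroys it.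

**Step 7**
Reactants: 10 the α,β-dihydroxysilane
Product: 12 bis(trimethylsilyl) compound with a C10(OSiMe3)=C9H2 enol ether and a C4–OSiMe3 ether (C6–OTBS and C8 dioxolane kept; 1S,4R,5S,6S), via potassium C4-alkoxide of the enol silane 11 (not isolated)
Conditions: KH (4 equiv), THF, 0 °C → rt; then Me3SiCl (4 equiv), Et3N, −78 → 0 °C
Reagents that add atoms: chlorotrimethylsilane, C[Si](C)(C)Cl
Why: Base treatment of an α,β-dihydroxysilane gives the silyl enol ether by a 1,2-Brook shift of silicon from C10 to its oxygen with β-elimination of the C9 oxygen (a Peterson-type loss of silanolate would converge on the same product after silylation), which fixes the enol double bond at C9=C10 without acid so the ketal survives, and Me3SiCl caps the C4 alkoxide.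

**Step 8**
Reactants: 12 the enol silane ketal
Product: 13 (1S,4R,5S,6S)-6-(tert-butyldimethylsilyloxy)-4-(trimethylsilyloxy)-8-[2-(trimethylsilyloxy)ethoxy]daucan-10-one (either configuration at C8)
Conditions: Me3SiOTf (1.2 equiv), 2,6-di-tert-butyl-4-methylpyridine (1.5 equiv), CH2Cl2 (0.005 M), −78 → −40 °C; Et3N, aq. NaHCO3
Reagents that add atoms: none
Why: In this intramolecular Mukaiyama aldol addition of a silyl enol ether to a ketal, Me3SiOTf opens the dioxolane to the C8 oxocarbenium ion and the unhindered C9 terminus attacks it to close the seven-membered ring, and since C9 is the only nucleophilic carbon neither C7 nor the C6 silyl ether is touched, while capture of the cation by the C4 oxygen is reversible and C–C bond formation is not.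

**Step 9**
Reactants: 13 the β-alkoxy ketone
Product: 14 (1S,4R,5S,6S)-6-(tert-butyldimethylsilyloxy)-4-(trimethylsilyloxy)dauc-8-en-10-one
Conditions: DBU (3 equiv), toluene, 60 °C
Reagents that add atoms: none
Why: E1cB elimination of the β-alkoxy group can only place the double bond at C8=C9, because C9 is the only α-carbon of the C10 ketone that carries hydrogen.

**Step 10**
Reactants: 14 the bis-silyl enone
Product: 15 (1S,4R,5S,6S)-4,6-dihydroxydauc-8-en-10-one
Conditions: HF·pyridine, THF/pyridine, 0 °C → rt
Reagents that add atoms: none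
Why: Fluoride cleavage of both silyl ethers under slightly acidic conditions avoids the γ-deprotonation of the enone that basic fluoride could cause.

**Step 11**
Reactants: 15 the diol enone; 16 4-acetoxybenzoic acid
Product: 17 (1S,4R,5S,6S)-6-(4-acetoxybenzoyloxy)-4-hydroxydauc-8-en-10-one
Conditions: 16 (1.5 equiv), EDC·HCl, DMAP, CH2Cl2, rt
Reagents that add atoms: none
Why: Steglich esterification acylates the secondary C6 hydroxyl, while the hindered tertiary C4 hydroxyl does not react.

**Step 12**
Reactants: 17 the acetoxybenzoate
Product: 18 (1S,4R,5S,6S)-4-hydroxy-6-(4-hydroxybenzoyloxy)dauc-8-en-10-one (target)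
Conditions: pyrrolidine (3 equiv), CH2Cl2, 0 °C
Reagents that add atoms: none
Why: Aminolysis removes the aryl acetate, which is far more electrophilic than the alkyl benzoate, so the phenol is freed without touching the C6 ester or the enone.

**Compound list**

1 | ethynyltrimethylsilane | C#C[Si](C)(C)C | starting material
2 | diisobutyl[1-(trimethylsilyl)ethenyl]aluminium | C=C([Si](C)(C)C)[Al](CC(C)C)CC(C)C | intermediate
3 | ethyl (2-methyl-1,3-dioxolan-2-yl)acetate | CCOC(=O)CC1(C)OCCO1 | starting material
4 | (2-methyl-1,3-dioxolan-2-yl)acetaldehyde | CC1(CC=O)OCCO1 | intermediate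
5 | 3-methylcyclopent-2-en-1-one | CC1=CC(=O)CC1 | starting material
6 | diisobutylaluminium enolate of (3S)-3-methyl-3-[1-(trimethylsilyl)ethenyl]cyclopentanone (enolate C4=C5) | C=C([Si](C)(C)C)[C@@]1(C)CCC(O[Al](CC(C)C)CC(C)C)=C1 | intermediate
7 | (2S,3S)-2-[(1S)-1-hydroxy-2-(2-methyl-1,3-dioxolan-2-yl)ethyl]-3-methyl-3-[1-(trimethylsilyl)ethenyl]cyclopentan-1-one | C=C([Si](C)(C)C)[C@@]1(C)CCC(=O)[C@@H]1[C@@H](O)CC2(C)OCCO2 | intermediate
8 | tert-butyldimethylsilyl ether of 7 at C6–O | C=C([Si](C)(C)C)[C@@]1(C)CCC(=O)[C@@H]1[C@@H](O[Si](C)(C)C(C)(C)C)CC2(C)OCCO2 | intermediate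
9 | (1R,2S,3S)-2-[(1S)-1-(tert-butyldimethylsilyloxy)-2-(2-methyl-1,3-dioxolan-2-yl)ethyl]-3-methyl-1-(propan-2-yl)-3-[1-(trimethylsilyl)ethenyl]cyclopentan-1-ol | C=C([Si](C)(C)C)[C@@]1(C)CC[C@@](O)(C(C)C)[C@@H]1[C@@H](O[Si](C)(C)C(C)(C)C)CC2(C)OCCO2 | intermediate
10 | α,β-dihydroxysilane from 9, HOCH2–C(OH)(SiMe3) on C1 | OCC(O)([Si](C)(C)C)[C@@]1(C)CC[C@@](O)(C(C)C)[C@@H]1[C@@H](O[Si](C)(C)C(C)(C)C)CC2(C)OCCO2 | intermediate
11 | potassium C4-alkoxide of the C10 trimethylsilyl enol ether | C=C(O[Si](C)(C)C)[C@@]1(C)CC[C@@]([O-])(C(C)C)[C@@H]1[C@@H](O[Si](C)(C)C(C)(C)C)CC2(C)OCCO2.[K+] | intermediate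
12 | C10 trimethylsilyl enol ether with C4–OSiMe3, C6–OTBS and C8 dioxolane | C=C(O[Si](C)(C)C)[C@@]1(C)CC[C@@](O[Si](C)(C)C)(C(C)C)[C@@H]1[C@@H](O[Si](C)(C)C(C)(C)C)CC2(C)OCCO2 | intermediate
13 | (1S,4R,5S,6S)-6-(tert-butyldimethylsilyloxy)-4-(trimethylsilyloxy)-8-[2-(trimethylsilyloxy)ethoxy]daucan-10-one | CC1(OCCO[Si](C)(C)C)CC(=O)[C@@]2(C)CC[C@@](O[Si](C)(C)C)(C(C)C)[C@@H]2[C@@H](O[Si](C)(C)C(C)(C)C)C1 | intermediate
14 | (1S,4R,5S,6S)-6-(tert-butyldimethylsilyloxy)-4-(trimethylsilyloxy)dauc-8-en-10-one | CC1=CC(=O)[C@@]2(C)CC[C@@](O[Si](C)(C)C)(C(C)C)[C@@H]2[C@@H](O[Si](C)(C)C(C)(C)C)C1 | intermediate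
15 | (1S,4R,5S,6S)-4,6-dihydroxydauc-8-en-10-one | CC1=CC(=O)[C@@]2(C)CC[C@@](O)(C(C)C)[C@@H]2[C@@H](O)C1 | intermediate
16 | 4-acetoxybenzoic acid | CC(=O)Oc1ccc(cc1)C(=O)O | starting material
17 | (1S,4R,5S,6S)-6-(4-acetoxybenzoyloxy)-4-hydroxydauc-8-en-10-one | CC1=CC(=O)[C@@]2(C)CC[C@@](O)(C(C)C)[C@@H]2[C@@H](OC(=O)c2ccc(OC(C)=O)cc2)C1 | intermediate
18 | (1S,4R,5S,6S)-4-hydroxy-6-(4-hydroxybenzoyloxy)dauc-8-en-10-one | CC1=CC(=O)[C@@]2(C)CC[C@@](O)(C(C)C)[C@@H]2[C@@H](OC(=O)c2ccc(O)cc2)C1 | target

**Step count**

Total: 12 steps. Longest linear sequence: 11 steps (step 1, then steps 3 to 12).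

**Steps most likely to fail**

1. Step 3. The hindered aluminium enolate next to the new quaternary carbon may add to the aldehyde too slowly, residual vinylalane may consume the aldehyde, or the anti/syn selectivity at C6 may be low. Fallback: the route sets out again from 5 and 2, and the conjugate addition is run as before to 6. The enolate is then silylated in the flask with Me3SiOTf and the trimethylsilyl enol ether F1 is isolated. MeLi in THF at 0 °C turns it into the lithium enolate F2, free of aluminium species. Aldehyde 4 is added at −78 °C, and the closed lithium chair should give the same anti aldol. The fallback rejoins the route at 7.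

2. Step 8. Reversible capture of the C8 cation by the C4 oxygen, or loss of a proton to an enol ether, may outrun the seven-membered ring closure. Fallback: the route sets out from 12. Dilute HCl in THF at 0 °C removes both trimethylsilyl groups and the dioxolane and gives the hydroxy diketone F3, in equilibrium with its C4–O–C8 lactol. KOtBu in tBuOH/THF at 0 °C then effects an intramolecular aldol condensation. Only the C9 enolate can reach the unhindered C8 ketone, the C10 ketone is neopentylic, and closure of C7 onto C10 would give a trans-fused bicyclo[3.3.0]octane. The product is the silyl-protected hydroxy enone F4. HF·pyridine as in step 10 removes the silyl group, and the fallback rejoins the route at 15.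

3. Step 5. Facial selectivity of the isopropyl addition may be poor, since the lower face is shielded by the C5 side chain and the C1 methyl and the upper face by the C1 silylvinyl group. Fallback: the route sets out from 7, with the C6 hydroxyl left free. Excess iPrMgCl/CeCl3 first forms the C6 alkoxide, which chelates the C4 carbonyl and locks the side chain on the lower face. Addition from the upper face should then give the diol F5. TBSOTf and 2,6-lutidine at −78 °C silylate only the secondary hydroxyl, and the fallback rejoins the route at 9.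

**Further compounds**

F1 | step 3 | trimethylsilyl enol ether of (3S)-3-methyl-3-[1-(trimethylsilyl)ethenyl]cyclopentanone | C=C([Si](C)(C)C)[C@@]1(C)CCC(O[Si](C)(C)C)=C1
F2 | step 3 | lithium enolate of (3S)-3-methyl-3-[1-(trimethylsilyl)ethenyl]cyclopentanone | C=C([Si](C)(C)C)[C@@]1(C)CCC(O[Li])=C1
F3 | step 8 | hydroxy diketone with C10 acetyl, C8 methyl ketone, C6–OTBS and free C4–OH | CC(=O)[C@@]1(C)CC[C@@](O)(C(C)C)[C@@H]1[C@@H](O[Si](C)(C)C(C)(C)C)CC(C)=O
F4 | step 8 | (1S,4R,5S,6S)-6-(tert-butyldimethylsilyloxy)-4-hydroxydauc-8-en-10-one | CC1=CC(=O)[C@@]2(C)CC[C@@](O)(C(C)C)[C@@H]2[C@@H](O[Si](C)(C)C(C)(C)C)C1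
F5 | step 5 | diol from isopropyl addition to unprotected 7 | C=C([Si](C)(C)C)[C@@]1(C)CC[C@@](O)(C(C)C)[C@@H]1[C@@H](O)CC2(C)OCCO2
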